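**Strategy.** Everything rests on forming the O21–C22 bond last. On ring C (C9, C17, C19, C20, C24, C23) the C20 oxygen and the C22 methyl on C23 are 1,3-syn-diaxial across C24, so a C20 alkoxy radical reaches a C22 hydrogen by 1,5-transfer and ring D closes in one operation with no new stereocentre. The precursor 24 is the ring D seco alcohol: spiro lactone B and ring A complete, enal in place, C14–OH as triethylsilyl ether, C20–OH free. Ring C comes from a copper-catalysed methyl addition; an epoxide keeps the C20 oxygen latent while C9, lactone B and ring A (Michael–aldol annulation) are built.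

Key step: step 16

Remark: atom labels C1–C26 follow the order of the target SMILES; the face of ring C that carries C22 is called the lower face; the antipode of the ligand in step 2 is chosen so that (R)-4 results.

Step 1
Reactants: 1 4,4-dimethylcyclohex-2-en-1-one
Product: 2 4,4-dimethylcyclohexa-2,5-dien-1-one
Conditions: DDQ, 1,4-dioxane, reflux
Reagents that add atoms: none
Why: DDQ dehydrogenation can only introduce the second double bond at the α′,β′ position because C4 is quaternary, and no stereocentre is formed.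

Step 2
Reactants: 2 4,4-dimethylcyclohexa-2,5-dien-1-one; 3 dimethylzinc
Product: 4 (R)-4,4,5-trimethylcyclohex-2-en-1-one
Conditions: ZnMe2, Cu(OTf)2 (2 mol %), binaphthol-derived N,N-bis(1-phenylethyl)phosphoramidite ligand (4 mol %), PhMe, −25 °C; aq. NH4Cl
Reagents that add atoms: dimethylzinc, C[Zn]C
Why: Copper-catalysed asymmetric conjugate addition desymmetrises the dienone by delivering methyl to one of the two enantiotopic faces of a β-carbon, so C23 is set by the ligand, and the less electrophilic mono-enone should not add a second methyl.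

Step 3
Reactants: 4 (R)-4,4,5-trimethylcyclohex-2-en-1-one
Product: 5 (1S,5R)-4,4,5-trimethylcyclohex-2-en-1-ol (hydroxyl cis to the 5-methyl)
Conditions: NaBH4, CeCl3·7H2O, MeOH, −78 °C
Reagents that add atoms: none
Why: Luche reduction gives 1,2-reduction only, with axial hydride attack on the half-chair that has the C23 methyl equatorial, so the hydroxyl should come out cis to that methyl, as in the reduction of carvone to cis-carveol.

Step 4
Reactants: 5 (1S,5R)-4,4,5-trimethylcyclohex-2-en-1-ol
Product: 6 (1S,2S,4R,6R)-4,5,5-trimethyl-7-oxabicyclo[4.1.0]heptan-2-ol (epoxide, hydroxyl and 4-methyl all cis)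
Conditions: VO(acac)2 (2 mol %), t-BuOOH, CH2Cl2, 0 °C → rt
Reagents that add atoms: tert-butyl hydroperoxide, CC(C)(C)OO
Why: Vanadium-catalysed hydroxyl-directed epoxidation delivers oxygen to the alkene face syn to the allylic alcohol, which places the future C20–O bond on the lower face, cis to C22.

Step 5
Reactants: 6 (1S,2S,4R,6R)-4,5,5-trimethyl-7-oxabicyclo[4.1.0]heptan-2-ol
Product: 7 (1R,4R,6R)-4,5,5-trimethyl-7-oxabicyclo[4.1.0]heptan-2-one
Conditions: Dess–Martin periodinane, CH2Cl2, rt
Reagents that add atoms: none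
Why: Dess–Martin oxidation restores the C17 ketone without touching the epoxide, and the resulting α,β-epoxy ketone can enolise only toward C9 while it keeps the C20 oxygen masked.

Step 6
Reactants: 7 (1R,4R,6R)-4,5,5-trimethyl-7-oxabicyclo[4.1.0]heptan-2-one; 8 methyl 2-(bromomethyl)prop-2-enoate
Product: 9 methyl 2-{[(1R,3R,4R,6R)-4,5,5-trimethyl-2-oxo-7-oxabicyclo[4.1.0]heptan-3-yl]methyl}prop-2-enoate
Conditions: LiN(iPr)2, THF, −78 °C; then 8, −78 → −40 °C
Reagents that add atoms: methyl 2-(bromomethyl)prop-2-enoate, C=C(CBr)C(=O)OC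
Why: Enolate alkylation with the reactive allylic bromide attaches the C8–C14–C12 unit at C9, the only enolisable position, and the C9 configuration is immaterial because this centre is planarised again in step 7.

Step 7
Reactants: 9 methyl 2-{[(1R,3R,4R,6R)-4,5,5-trimethyl-2-oxo-7-oxabicyclo[4.1.0]heptan-3-yl]methyl}prop-2-enoate; 10 formaldehyde (monomeric, from cracked paraformaldehyde)
Product: 11 methyl 2-{[(1R,3S,4S,6R)-3-(hydroxymethyl)-4,5,5-trimethyl-2-oxo-7-oxabicyclo[4.1.0]heptan-3-yl]methyl}prop-2-enoate
Conditions: LiN(SiMe3)2, THF, −78 → −40 °C; CH2O (g), −78 °C; AcOH quench at −78 °C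
Reagents that add atoms: formaldehyde, C=O
Why: Aldol addition of the tetrasubstituted lithium enolate to formaldehyde makes C9 quaternary, with the electrophile entering anti to the pseudo-axial C22 methyl and the epoxide, so C10 should end on the upper face and the C8 chain on the lower face.

Step 8
Reactants: 11 methyl 2-{[(1R,3S,4S,6R)-3-(hydroxymethyl)-4,5,5-trimethyl-2-oxo-7-oxabicyclo[4.1.0]heptan-3-yl]methyl}prop-2-enoate
Product: 13 spiro keto lactone (ring B = C8H2–C9–C10H2–O11–C12(=O)–C14(=O), spiro at C9 to the epoxy ketone ring C; C8 on the lower face, C10 on the upper face; largely enolised at C8=C14), via keto ester 12 (not isolated)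
Conditions: O3, CH2Cl2, −78 °C; Me2S; then PPTS (cat.), PhMe, 80 °C
Reagents that add atoms: ozone, [O-][O+]=O
Why: Ozonolysis cleaves the only alkene to the α-keto ester, and acid-catalysed transesterification by the C10 hydroxyl closes the six-membered lactone B without creating a stereocentre.

Step 9
Reactants: 13 spiro keto lactone; 14 methyl vinyl ketone
Product: 16 trans-fused ketol (ring A cyclohexanone with C5=O fused to lactone B at C8–C14; C14–OH axial and anti to C8–H; on ring B the C17 arm of ring C axial, the C23 arm equatorial), via Michael adduct 15 (not isolated)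
Conditions: Et3N (0.2 equiv), CH2Cl2, 0 °C; then DBU (0.1 equiv), rt
Reagents that add atoms: methyl vinyl ketone, CC(=O)C=C
Why: Robinson-type annulation (Michael addition of the enolised keto lactone at C8, then aldol of the methyl ketone onto the activated C14 ketone): spiro C9 always places one substituent axial on ring B, so C16 should attack equatorially, and the reversible sequence should settle on the trans-fused ketol with the smaller C17 arm axial, which sets C8 and C14.

Step 10
Reactants: 16 trans-fused ketol
Product: 17 C14 triethylsilyl ether of 16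
Conditions: Et3SiOTf, 2,6-lutidine, CH2Cl2, −78 → 0 °C; aq. NaHCO3
Reagents that add atoms: triethylsilyl trifluoromethanesulfonate, CC[Si](CC)(CC)OS(=O)(=O)C(F)(F)F
Why: Silylation with the silyl triflate protects the hindered tertiary alcohol, which stops retro-aldol opening of ring A in the basic steps ahead and keeps this oxygen out of the radical step.

Step 11
Reactants: 17 C14 triethylsilyl ether of 16; 18 (methoxymethyl)triphenylphosphonium chloride
Product: 20 C5 carbaldehyde (formyl equatorial on ring A, trans to the C8–C9 bond; epoxy ketone, lactone and silyl ether as in 17), via enol ether 19 (not isolated)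
Conditions: KN(SiMe3)2, THF, 0 °C; then PPTS, acetone/H2O, 40 °C; then DBU (0.1 equiv), CH2Cl2, rt
Reagents that add atoms: (methoxymethyl)triphenylphosphonium chloride, COC[P+](c1ccccc1)(c1ccccc1)c1ccccc1.[Cl-]; water, O
Why: Wittig methoxymethylenation takes place at the unhindered C5 ketone (C17 is shielded by quaternary C9), enol ether hydrolysis gives the aldehyde, and base equilibration places the formyl group equatorial, away from the axial C14 silyl ether, which sets C5.

Step 12
Reactants: 20 C5 carbaldehyde; 18 (methoxymethyl)triphenylphosphonium chloride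
Product: 21 C5 (2-methoxyvinyl) enol ether (E/Z mixture)
Conditions: KN(SiMe3)2, THF, −78 → 0 °C
Reagents that add atoms: (methoxymethyl)triphenylphosphonium chloride, COC[P+](c1ccccc1)(c1ccccc1)c1ccccc1.[Cl-]
Why: A second Wittig methoxymethylenation turns the aldehyde into an enol ether, a masked C2–C3 acetaldehyde unit that tolerates the electron-transfer reduction of step 13.

Step 13
Reactants: 21 C5 (2-methoxyvinyl) enol ether
Product: 22 β-hydroxy ketone (C20–OH on the lower face, cis to C22; C19 now CH2; enol ether retained)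
Conditions: SmI2 (2.2 equiv), THF/MeOH, −78 °C
Reagents that add atoms: none
Why: SmI2 reduces the α,β-epoxy ketone selectively, the ketyl cleaving the C19–O bond, so the β-hydroxy ketone is released with the C20 configuration from step 4 unchanged.

Step 14
Reactants: 22 β-hydroxy ketone
Product: 23 C5 acetaldehyde (C5–CH2–CHO)
Conditions: PPTS, acetone/H2O, 40 °C
Reagents that add atoms: water, O
Why: Mild acid hydrolysis of the methyl enol ether unmasks the aldehyde without cleaving the tertiary silyl ether or dehydrating the β-hydroxy ketone.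

Step 15
Reactants: 23 C5 acetaldehyde; 10 formaldehyde (37 % aqueous)
Product: 24 ring D seco alcohol, (5R,8S,9R,14S,20S,23S) in target numbering (enal, C14–OSiEt3, C20–OH, C22 methyl)
Conditions: pyrrolidine (0.2 equiv), EtCO2H (0.2 equiv), i-PrOH, 45 °C
Reagents that add atoms: formaldehyde, C=O
Why: Amine-catalysed α-methylenation (Mannich condensation with formaldehyde, then elimination) converts the CH2–CHO unit into the 2-substituted acrolein without creating a stereocentre.

Step 16
Reactants: 24 ring D seco alcohol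
Product: 27 target C14 triethylsilyl ether (ring D closed), via hypoiodite 25 (not isolated), via C22 iodide 26 (not isolated)
Conditions: PhI(OAc)2 (1.6 equiv), I2 (1.0 equiv), cyclohexane/CH2Cl2, visible light (tungsten lamp), 25 °C
Reagents that add atoms: none
Why: Acetyl hypoiodite made from PhI(OAc)2 and I2 converts the C20 alcohol into hypoiodite 25; light cleaves the O–I bond, the C20 alkoxy radical takes a hydrogen from C22 through a six-membered chair-like transition state (1,5-hydrogen atom transfer), the C22 radical is iodinated to 26, and O21 displaces iodide. The closest known reaction is the hypoiodite reaction that converts 1,3-diaxial alcohol and methyl pairs into tetrahydrofurans. Ring D closes in the 5-exo-tet mode. No stereocentre is created, and C20 and C23 are retained. The step needs site selectivity and hydrogen transfer faster than β-scission of C19–C20 or C20–C24: C22 is the only hydrogen-bearing carbon five atoms from the oxygen, and in the chair of ring C with C8 equatorial the C20 oxygen and C22 are syn-diaxial. The C14 oxygen is silylated and the enal is electron-poor, so neither should compete.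

Step 17
Reactants: 27 target C14 triethylsilyl ether
Product: 28 target CNP0525385.1
Conditions: HF·pyridine, THF, 0 °C → rt
Reagents that add atoms: none
Why: Fluoride-mediated desilylation frees the tertiary alcohol under conditions that should leave the lactone, the enal and the β-alkoxy ketone untouched.

**Compound list**

1 | 4,4-dimethylcyclohex-2-en-1-one | CC1(C)CCC(=O)C=C1 | starting material
2 | 4,4-dimethylcyclohexa-2,5-dien-1-one | CC1(C)C=CC(=O)C=C1 | intermediate
3 | dimethylzinc | C[Zn]C | starting material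
4 | (R)-4,4,5-trimethylcyclohex-2-en-1-one | C1C(=O)C=CC(C)(C)[C@@H]1C | intermediate
5 | (1S,5R)-4,4,5-trimethylcyclohex-2-en-1-ol | C1[C@H](O)C=CC(C)(C)[C@@H]1C | intermediate
6 | (1S,2S,4R,6R)-4,5,5-trimethyl-7-oxabicyclo[4.1.0]heptan-2-ol | C1[C@H](O)[C@@H]2O[C@@H]2C(C)(C)[C@@H]1C | intermediate
7 | (1R,4R,6R)-4,5,5-trimethyl-7-oxabicyclo[4.1.0]heptan-2-one | C1C(=O)[C@@H]2O[C@@H]2C(C)(C)[C@@H]1C | intermediate
8 | methyl 2-(bromomethyl)prop-2-enoate | C=C(CBr)C(=O)OC | starting material
9 | methyl 2-{[(1R,3R,4R,6R)-4,5,5-trimethyl-2-oxo-7-oxabicyclo[4.1.0]heptan-3-yl]methyl}prop-2-enoate | COC(=O)C(=C)C[C@H]1C(=O)[C@@H]2O[C@@H]2C(C)(C)[C@@H]1C | intermediate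
10 | formaldehyde | C=O | starting material
11 | methyl 2-{[(1R,3S,4S,6R)-3-(hydroxymethyl)-4,5,5-trimethyl-2-oxo-7-oxabicyclo[4.1.0]heptan-3-yl]methyl}prop-2-enoate | C=C(C(=O)OC)C[C@]1(CO)C(=O)[C@@H]2O[C@@H]2C(C)(C)[C@@H]1C | intermediate
12 | keto ester: methyl 3-[(1R,3S,4S,6R)-3-(hydroxymethyl)-4,5,5-trimethyl-2-oxo-7-oxabicyclo[4.1.0]heptan-3-yl]-2-oxopropanoate | COC(=O)C(=O)C[C@]1(CO)C(=O)[C@@H]2O[C@@H]2C(C)(C)[C@@H]1C | intermediate
13 | spiro keto lactone (ring B with C14 ketone, spiro at C9 to epoxy ketone ring C; keto form drawn) | O=C1C[C@]2(COC1=O)C(=O)[C@@H]3O[C@@H]3C(C)(C)[C@@H]2C | intermediate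
14 | methyl vinyl ketone | CC(=O)C=C | starting material
15 | Michael adduct: C8-(3-oxobutyl) keto lactone | CC(=O)CC[C@H]1[C@]2(COC(=O)C1=O)C(=O)[C@@H]3O[C@@H]3C(C)(C)[C@@H]2C | intermediate
16 | trans-fused ketol (ring A with C5 ketone, axial C14–OH, lactone B, epoxy ketone ring C) | O=C1CC[C@H]2[C@]3(COC(=O)[C@]2(O)C1)C(=O)[C@@H]4O[C@@H]4C(C)(C)[C@@H]3C | intermediate
17 | C14 triethylsilyl ether of 16 | O=C1CC[C@H]2[C@]3(COC(=O)[C@]2(O[Si](CC)(CC)CC)C1)C(=O)[C@@H]4O[C@@H]4C(C)(C)[C@@H]3C | intermediate
18 | (methoxymethyl)triphenylphosphonium chloride | COC[P+](c1ccccc1)(c1ccccc1)c1ccccc1.[Cl-] | starting material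
19 | enol ether: C5 methoxymethylene derivative of 17 | COC=C1CC[C@H]2[C@]3(COC(=O)[C@]2(O[Si](CC)(CC)CC)C1)C(=O)[C@@H]4O[C@@H]4C(C)(C)[C@@H]3C | intermediate
20 | C5 carbaldehyde (formyl equatorial) | O=C[C@@H]1CC[C@H]2[C@]3(COC(=O)[C@]2(O[Si](CC)(CC)CC)C1)C(=O)[C@@H]4O[C@@H]4C(C)(C)[C@@H]3C | intermediate
21 | C5 (2-methoxyvinyl) enol ether, E/Z mixture | COC=C[C@@H]1CC[C@H]2[C@]3(COC(=O)[C@]2(O[Si](CC)(CC)CC)C1)C(=O)[C@@H]4O[C@@H]4C(C)(C)[C@@H]3C | intermediate
22 | β-hydroxy ketone (C20–OH cis to C22), enol ether retained | COC=C[C@@H]1CC[C@H]2[C@]3(COC(=O)[C@]2(O[Si](CC)(CC)CC)C1)C(=O)C[C@H](O)C(C)(C)[C@@H]3C | intermediate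
23 | C5 acetaldehyde (C5–CH2–CHO) | O=CC[C@@H]1CC[C@H]2[C@]3(COC(=O)[C@]2(O[Si](CC)(CC)CC)C1)C(=O)C[C@H](O)C(C)(C)[C@@H]3C | intermediate
24 | ring D seco alcohol (key-step precursor) | C=C(C=O)[C@@H]1CC[C@H]2[C@]3(COC(=O)[C@]2(O[Si](CC)(CC)CC)C1)C(=O)C[C@H](O)C(C)(C)[C@@H]3C | intermediate
25 | C20 hypoiodite of 24 | C=C(C=O)[C@@H]1CC[C@H]2[C@]3(COC(=O)[C@]2(O[Si](CC)(CC)CC)C1)C(=O)C[C@H](OI)C(C)(C)[C@@H]3C | intermediate
26 | C22 iodide (C22H2I, C20–OH) | C=C(C=O)[C@@H]1CC[C@H]2[C@]3(COC(=O)[C@]2(O[Si](CC)(CC)CC)C1)C(=O)C[C@H](O)C(C)(C)[C@@H]3CI | intermediate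
27 | target C14 triethylsilyl ether | C=C(C=O)[C@@H]1CC[C@H]2[C@]3(COC(=O)[C@]2(O[Si](CC)(CC)CC)C1)C(=O)C[C@@H]1OC[C@H]3C1(C)C | intermediate
28 | target CNP0525385.1 | C=C(C=O)[C@@H]1CC[C@H]2[C@]3(COC(=O)[C@]2(O)C1)C(=O)C[C@@H]1OC[C@H]3C1(C)C | target

Total step count: 17 steps.
Longest linear sequence: 17 steps (1 → 28); compounds 3, 8, 10, 14 and 18 are bought.

**Steps most likely to fail**

Step 16. The C20 alkoxy radical may fragment (β-scission of C19–C20 or C20–C24) faster than it transfers hydrogen, and the acid formed may strip the silyl ether. Fallback: the C22 methyl is functionalised by the Barton nitrite ester reaction instead. Setting out from 24, nitrosyl chloride in pyridine gives the C20 nitrite ester F1. Irradiation moves NO to C22 and the nitroso compound tautomerises to the C22 oxime F2. Buffered aqueous TiCl3 hydrolyses the oxime to the C22 aldehyde, which closes onto O21 as the C22 lactol F3. Ionic reduction (Et3SiH, BF3·OEt2, −78 °C) removes the lactol hydroxyl and the route is rejoined at 27.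

Step 9. The annulation may stall at the Michael stage, alkylate C8 twice, lose water from the ketol, or close to the cis ring fusion. Fallback: ring A is assembled by two allylations and ring-closing metathesis. Setting out from 13, allyl methyl carbonate and Pd(PPh3)4 give the C8-allyl keto lactone F4. Zinc-mediated Barbier addition of 3-bromo-2-methoxyprop-1-ene to the C14 ketone, anti to the C8 allyl group, gives the C14 tertiary alcohol F5. The second-generation Grubbs catalyst RuCl2(=CHPh)(PCy3)(H2IMes) closes ring A as the cyclic enol ether F6, and mild acid hydrolysis rejoins the route at 16.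

Step 7. Deprotonation of the hindered C9–H may be slow, the lithium aldolate may revert (retro-aldol) or add to the acrylate (oxa-Michael), and facial selectivity at C9 may be poor. Fallback: a Lewis-acid Mukaiyama aldol replaces the basic aldol. Setting out from 9, the enolate is trapped with Me3SiCl as the trimethylsilyl enol ether F7, which is hydroxymethylated with aqueous formaldehyde and catalytic Sc(OTf)3, rejoining the route at 11 without a basic aldolate.

**Further compounds**

F1 | step 16 | C20 nitrite ester | C=C(C=O)[C@@H]1CC[C@H]2[C@]3(COC(=O)[C@]2(O[Si](CC)(CC)CC)C1)C(=O)C[C@H](ON=O)C(C)(C)[C@@H]3C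
F2 | step 16 | C22 oxime | C=C(C=O)[C@@H]1CC[C@H]2[C@]3(COC(=O)[C@]2(O[Si](CC)(CC)CC)C1)C(=O)C[C@H](O)C(C)(C)[C@@H]3C=NO
F3 | step 16 | C22 lactol | C=C(C=O)[C@@H]1CC[C@H]2[C@]3(COC(=O)[C@]2(O[Si](CC)(CC)CC)C1)C(=O)C[C@@H]1OC(O)[C@H]3C1(C)C
F4 | step 9 | C8-allyl keto lactone | C=CC[C@H]1[C@]2(COC(=O)C1=O)C(=O)[C@@H]3O[C@@H]3C(C)(C)[C@@H]2C
F5 | step 9 | C14 tertiary alcohol | C=CC[C@H]1[C@]2(COC(=O)[C@]1(O)CC(=C)OC)C(=O)[C@@H]3O[C@@H]3C(C)(C)[C@@H]2C
F6 | step 9 | cyclic enol ether | COC1=CC[C@H]2[C@]3(COC(=O)[C@]2(O)C1)C(=O)[C@@H]4O[C@@H]4C(C)(C)[C@@H]3C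
F7 | step 7 | trimethylsilyl enol ether | C=C(C(=O)OC)CC1=C(O[Si](C)(C)C)[C@@H]2O[C@@H]2C(C)(C)[C@@H]1C
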